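The red run held twice the catalyst of the blue run, and the violet run 2.23 times its starting material. Yet at 50.0 min the sum [starting material] + [target], which I called the pool, read 37.5% in blue, 37.8% in violet and 40.4% in red. These lie close together, so I drew one rough curve for the three runs, with the pool halving in equal times.

| flask | starting material | protic impurity | catalyst | remark | time |
|---|---|---|---|---|---|
| blue | 0.43 M | 0.64 M | 64 mM | run made earlier |  |
| violet | 0.96 M | 0.64 M | 64 mM | run made earlier |  |
| red | 0.64 M | 0.64 M | 130 mM | run made earlier |  |
| autumn | 0.64 M | 0.640 M | 64 mM |  | 3.0 h |
| noon | 0.64 M | 0.640 M | 64 mM |  | 1.5 h |
| dusk | 0.64 M | 0.640 M | 64 mM |  | 2.0 h |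

- blue (time / min: side product / %, starting material / %, target / %): 4.00: 4.2, 85.9, 6.7; 8.00: 9.0, 70.9, 10.1; 12.0: 13.4, 62.6, 11.8; 20.0: 16.4, 48.8, 14.2; 30.0: 24.5, 38.4, 12.8; 50.0: 32.3, 26.6, 10.9
- violet (time / min: side product / %, starting material / %, target / %): 10.0: 10.8, 67.5, 13.6; 20.0: 17.0, 50.4, 15.3; 25.0: 21.4, 44.1, 13.8; 40.0: 29.8, 32.8, 15.1; 50.0: 32.4, 26.0, 11.8
- red (time / min: side product / %, starting material / %, target / %): 5.00: 6.3, 76.2, 9.6; 15.0: 15.3, 54.5, 17.5; 25.0: 21.2, 43.2, 13.8; 40.0: 29.3, 32.7, 12.4; 50.0: 30.7, 29.0, 11.4

(each reading ± 1 percentage point)

- the numbers in the tables scatter with a standard deviation of 1 percentage point

1. which of these there is most of at the end, counted by the starting material in it, autumn (side product / target / starting material)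
2. which of these there is most of at the end, counted by the starting material in it, noon (side product / target / starting material)
3. which of these there is most of at the end, counted by the starting material in it, dusk (side product / target / starting material)
4. amount of the one of these that there is most of at the end, in percent of the starting material charged, autumn
5. amount of the one of these that there is most of at the end, in percent of the starting material charged, noon
6. amount of the one of these that there is most of at the end, in percent of the starting material charged, dusk

The mean pool at that reading, 38.6%, gave a halving time of 36.4 min. Side product over pool lost, pooled at the same reading, gave 51.8%. This is the side share, a selectivity: side product gained per unit of pool lost.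

That halving time is an average over the first 50.0 min and no decay law: for 8.00 min it gives a pool of 85.9%, above the 81.0% that the blue run read, so what follows is an estimate. [Side product] should follow the side share times the pool lost. At the start that predicts 3.80% by 4.00 min, and the blue run read 4.2%. Starting material made up 70.5% of the pool at that reading, more than target. Side product therefore crosses starting material when the pool reaches 42.3%, at 45.1 min. Every asked time lies later, so I chose side product throughout. The knee follows, and the curve runs into a level equal to the side share. Noon, at 2.47 halving times, gives 42.4%; dusk, at 3.30, gives 46.5%; autumn, at 4.95, gives 50.1%.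

The forecast said of side product, “It dominates at all three times”, and put it at 42% in noon, 46% in dusk and 52% in autumn. My curve matched it in noon and dusk but lay lower in autumn, where the forecast stood at about my level.

The flasks held most side product in noon, 43.0%; most side product in dusk, 47.5%; and most side product in autumn, 52.4%.

    starting material + catalyst ⇌ catalyst + target (K = 0.330, k = 0.280 /M/min)
    starting material → side product (k = 0.0130 /min)
    starting material + protic impurity → quenched substrate (k = 0.0210 /M/min)

Counted from the dusk flask itself, the side share came to 55.0%, above my reading. The neighbour is that same flask read at 30 min, before my crossing. For it my curve gives a pool of 56.5% and side product of 22.5%. The neighbour held a pool of 54.0%, and its largest share was starting material, at 39.5% against 24.0% of side product.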